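The oxolane is disconnected at both ring C–O bonds, O1–C2 and O1–C5. Each of these carbons is benzylic to a 4-hydroxy-3,5-dimethoxyphenyl ring with a free para phenol, the arrangement from which a flavin-dependent 4-alkylphenol oxidase draws para-quinone methides. In one operation the enzyme should oxidise both benzylic CH2 groups of a twofold-symmetric (2R,3R)-dibenzylbutane-1,4-diol bisphenol whose primary hydroxyls are locked in a seven-membered acetonide. Water adds to the first methide and sets C2, then the new hydroxyl closes onto the second methide and sets C5 and the ring. C3 and C4 come from an auxiliary-controlled oxidative enolate dimerisation; weak aqueous acid finally removes the acetonide.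

Key step: step 8

Remarks on the chemistry (they hold for all steps below):
- Atom numbers O1 and C2 to C5 refer to the oxolane ring of the target, which is the all-trans (2S,3R,4R,5S) isomer. Compounds 15 and 19 carry the same configuration at the two backbone centres as the target.
- The auxiliary is fixed as the (S) enantiomer, since this is the one that leads to the (R,R) dimer and hence to (3R,4R).
- Benzylation of the phenol also esterifies the acid, so a saponification is built into the same step.
- Assumption: the oxidase is a purified, engineered member of the vanillyl-alcohol oxidase/eugenol oxidase family, found by screening a variant panel. Wild-type vanillyl-alcohol oxidase hydrates the methides of short 4-alkylphenols with the opposite (R) sense, so a variant with inverted water delivery is specified.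
- The seven-membered acetal is kept on purpose: it masks both primary oxygens in one compact ring, preserves the twofold symmetry, and its trans-5,6-disubstituted ring holds the two benzylic carbons gauche.

Step 1
Reactants: 1 sinapic acid
Product: 2 3-(4-hydroxy-3,5-dimethoxyphenyl)propanoic acid
Conditions: H2 (1 atm), 10% Pd/C, MeOH, rt
Reagents that add atoms: none
Why: Heterogeneous catalytic hydrogenation saturates only the cinnamate C=C, the arene, phenol and acid being inert under these conditions, and no stereocentre is formed.

Step 2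
Reactants: 2 3-(4-hydroxy-3,5-dimethoxyphenyl)propanoic acid; 3 benzyl bromide
Product: 5 3-(4-benzyloxy-3,5-dimethoxyphenyl)propanoic acid, via benzyl ester 4 (not isolated)
Conditions: BnBr (2.3 equiv), K2CO3, DMF, 60 °C; then NaOH, MeOH/H2O, 60 °C; HCl work-up
Reagents that add atoms: benzyl bromide (BrCc1ccccc1); sodium hydroxide ([Na+].[OH-])
Why: Williamson etherification of the phenoxide runs alongside O-alkylation of the carboxylate, and the following saponification by acyl–oxygen cleavage, in which the hydroxide oxygen ends up in the carboxyl group, removes only the benzyl ester because the aryl benzyl ether is stable to hydroxide.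

Step 3
Reactants: 5 3-(4-benzyloxy-3,5-dimethoxyphenyl)propanoic acid; 6 (S)-4-benzyl-2-oxazolidinone
Product: 8 (S)-4-benzyl-3-[3-(4-benzyloxy-3,5-dimethoxyphenyl)propanoyl]oxazolidin-2-one, via mixed pivalic anhydride 7 (not isolated)
Conditions: PivCl, Et3N, THF, −20 °C; then 6, LiCl, −20 °C to rt
Reagents that add atoms: (S)-4-benzyl-2-oxazolidinone (O=C1N[C@@H](Cc2ccccc2)CO1)
Why: N-acylation of the oxazolidinone through a mixed anhydride should occur at the less hindered arylpropanoyl carbonyl, and it installs the (S) auxiliary that later directs both new centres to R.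

Step 4
Reactants: 8 (S)-4-benzyl-3-[3-(4-benzyloxy-3,5-dimethoxyphenyl)propanoyl]oxazolidin-2-one (two molecules)
Product: 11 (4S,4'S)-3,3'-[(2R,3R)-2,3-bis(4-benzyloxy-3,5-dimethoxybenzyl)butanedioyl]bis(4-benzyloxazolidin-2-one), via lithium Z-enolate 9 (not isolated), via trichlorotitanium enolate 10 (not isolated)
Conditions: LiN(iPr)2 (1.05 equiv), THF, −78 °C; then TiCl4 (1.05 equiv), −78 to 0 °C
Reagents that add atoms: none
Why: In this oxidative enolate homocoupling, known for 3-arylpropanoyl oxazolidinones, the chelated Z-enolate passes one electron to tetravalent titanium (which becomes trivalent) and the two α-carbons join, each on the face opposite the auxiliary benzyl group, which for the (S) auxiliary gives the twofold-symmetric (R,R) dimer.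

Step 5
Reactants: 11 (4S,4'S)-3,3'-[(2R,3R)-2,3-bis(4-benzyloxy-3,5-dimethoxybenzyl)butanedioyl]bis(4-benzyloxazolidin-2-one)
Product: 12 (2R,3R)-2,3-bis(4-benzyloxy-3,5-dimethoxybenzyl)butane-1,4-diol
Conditions: LiBH4, MeOH (4 equiv), THF, 0 °C to rt
Reagents that add atoms: none
Why: Reductive cleavage of the N-acyl oxazolidinones by hydride attack at the exocyclic carbonyls should give the diol and free the auxiliary, and the weakly basic medium leaves the two α-centres (R,R).

Step 6
Reactants: 12 (2R,3R)-2,3-bis(4-benzyloxy-3,5-dimethoxybenzyl)butane-1,4-diol; 13 2,2-dimethoxypropane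
Product: 14 (5R,6R)-5,6-bis(4-benzyloxy-3,5-dimethoxybenzyl)-2,2-dimethyl-1,3-dioxepane
Conditions: Me2C(OMe)2, TsOH (cat.), CH2Cl2, 5 Å molecular sieves, rt; Et3N quench
Reagents that add atoms: 2,2-dimethoxypropane (COC(C)(C)OC)
Why: Acid-catalysed transketalisation should close the trans-2,3-disubstituted 1,4-diol to the seven-membered isopropylidene acetal, a known ring type for such diols, driven by removal of methanol and touching no stereocentre.

Step 7
Reactants: 14 (5R,6R)-5,6-bis(4-benzyloxy-3,5-dimethoxybenzyl)-2,2-dimethyl-1,3-dioxepane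
Product: 15 (5R,6R)-5,6-bis(4-hydroxy-3,5-dimethoxybenzyl)-2,2-dimethyl-1,3-dioxepane
Conditions: H2 (1 atm), 10% Pd/C, NaHCO3 (solid), EtOAc, rt
Reagents that add atoms: none
Why: Hydrogenolysis cleaves the two aryl benzyl ethers, the only benzylic C–O bonds present, while the buffered aprotic medium keeps the acid-labile acetal intact.

Step 8
Reactants: 15 (5R,6R)-5,6-bis(4-hydroxy-3,5-dimethoxybenzyl)-2,2-dimethyl-1,3-dioxepane
Product: 19 huazhongilexin 9,9'-O-isopropylidene acetal, via first quinone methide 16 (not isolated), via benzylic (S)-carbinol 17 (not isolated), via second quinone methide 18 (not isolated)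
Conditions: engineered eugenol oxidase variant (FAD-dependent 4-alkylphenol oxidase of the vanillyl-alcohol oxidase family, purified), air, K2HPO4/KH2PO4 buffer pH 7.5, DMSO (10% v/v), 25 °C
Reagents that add atoms: water (O)
Why: Proposed new method: the phenolate of 15 held in the active site passes a benzylic hydride to the flavin, the enzyme-bound para-quinone methide 16 takes up active-site water to give carbinol 17, O2 returns the flavin to its oxidised form, and a second turnover on the other arm gives methide 18, whose exocyclic carbon is captured by the C2 hydroxyl. The closest known reaction type is the benzylic hydroxylation of 4-alkylphenols, 2,6-dimethoxy cases included, by vanillyl-alcohol oxidase and eugenol oxidase; a substrate of this size and a double oxidation that ends in ether formation have not been shown. The oxolane closes by 5-exo-trig oxa-Michael addition of O1 to C5, the methide C=C lying outside the new ring. C2 is set by the enzyme, which must deliver water to the methide face that leads to the (S)-alcohol, the sense known for variants of this enzyme class in which the aspartate base sits on the opposite wall of the cavity, so a variant of that type with a widened cavity is proposed. C5 is set by the substrate, the ring closing with the aryl group anti to the C4 CH2O arm to give the all-trans oxolane. The step needs attack by the C2 hydroxyl in preference to a primary oxygen or bulk water, and no loss of the C3–H or C4–H proton from the methides: the acetonide masks both primary oxygens and its trans-5,6-disubstituted ring holds the two benzylic carbons gauche, within reach of each other, while the twofold symmetry of 15 makes the choice of the first arm irrelevant.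

Step 9
Reactants: 19 huazhongilexin 9,9'-O-isopropylidene acetal
Product: 20 huazhongilexin
Conditions: AcOH/H2O/THF (3:1:1), rt
Reagents that add atoms: none
Why: Acid-catalysed acetal hydrolysis should open the seven-membered isopropylidene acetal at the ketal carbon well before the benzylic ring C–O bonds ionise in this weak acid, so all four stereocentres stay as set.

Compound list
1 | sinapic acid, (E)-3-(4-hydroxy-3,5-dimethoxyphenyl)prop-2-enoic acid | COc1cc(/C=C/C(=O)O)cc(OC)c1O | starting material
2 | 3-(4-hydroxy-3,5-dimethoxyphenyl)propanoic acid | COc1cc(CCC(=O)O)cc(OC)c1O | intermediate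
3 | benzyl bromide | BrCc1ccccc1 | starting material
4 | benzyl 3-(4-benzyloxy-3,5-dimethoxyphenyl)propanoate (not isolated) | COc1cc(CCC(=O)OCc2ccccc2)cc(OC)c1OCc1ccccc1 | intermediate
5 | 3-(4-benzyloxy-3,5-dimethoxyphenyl)propanoic acid | COc1cc(CCC(=O)O)cc(OC)c1OCc1ccccc1 | intermediate
6 | (S)-4-benzyl-2-oxazolidinone | O=C1N[C@@H](Cc2ccccc2)CO1 | starting material
7 | mixed anhydride of 5 with pivalic acid (not isolated) | COc1cc(CCC(=O)OC(=O)C(C)(C)C)cc(OC)c1OCc1ccccc1 | intermediate
8 | (S)-4-benzyl-3-[3-(4-benzyloxy-3,5-dimethoxyphenyl)propanoyl]oxazolidin-2-one | COc1cc(CCC(=O)N2[C@@H](Cc3ccccc3)COC2=O)cc(OC)c1OCc1ccccc1 | intermediate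
9 | lithium Z-enolate of 8 (not isolated) | COc1cc(C/C=C(\O[Li])N2[C@@H](Cc3ccccc3)COC2=O)cc(OC)c1OCc1ccccc1 | intermediate
10 | trichlorotitanium Z-enolate of 8 (not isolated) | COc1cc(C/C=C(\O[Ti](Cl)(Cl)Cl)N2[C@@H](Cc3ccccc3)COC2=O)cc(OC)c1OCc1ccccc1 | intermediate
11 | (4S,4'S)-3,3'-[(2R,3R)-2,3-bis(4-benzyloxy-3,5-dimethoxybenzyl)butanedioyl]bis(4-benzyloxazolidin-2-one) | COc1cc(C[C@@H](C(=O)N2[C@@H](Cc3ccccc3)COC2=O)[C@@H](Cc2cc(OC)c(OCc3ccccc3)c(OC)c2)C(=O)N2[C@@H](Cc3ccccc3)COC2=O)cc(OC)c1OCc1ccccc1 | intermediate
12 | (2R,3R)-2,3-bis(4-benzyloxy-3,5-dimethoxybenzyl)butane-1,4-diol | OC[C@H](Cc1cc(OC)c(OCc2ccccc2)c(OC)c1)[C@@H](Cc1cc(OC)c(OCc2ccccc2)c(OC)c1)CO | intermediate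
13 | 2,2-dimethoxypropane | COC(C)(C)OC | starting material
14 | (5R,6R)-5,6-bis(4-benzyloxy-3,5-dimethoxybenzyl)-2,2-dimethyl-1,3-dioxepane | CC1(C)OC[C@H](Cc2cc(OC)c(OCc3ccccc3)c(OC)c2)[C@@H](Cc2cc(OC)c(OCc3ccccc3)c(OC)c2)CO1 | intermediate
15 | (5R,6R)-5,6-bis(4-hydroxy-3,5-dimethoxybenzyl)-2,2-dimethyl-1,3-dioxepane, precursor of the key step | CC1(C)OC[C@H](Cc2cc(OC)c(O)c(OC)c2)[C@@H](Cc2cc(OC)c(O)c(OC)c2)CO1 | intermediate
16 | mono(para-quinone methide) of 15, one benzylic carbon now CH= on a 3,5-dimethoxy-4-oxocyclohexa-2,5-dienylidene ring (not isolated) | CC1(C)OC[C@H](C=C2C=C(OC)C(=O)C(OC)=C2)[C@@H](Cc2cc(OC)c(O)c(OC)c2)CO1 | intermediate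
17 | (S)-benzylic carbinol, 15 carrying OH at one benzylic carbon (not isolated) | CC1(C)OC[C@H]([C@H](O)c2cc(OC)c(O)c(OC)c2)[C@@H](Cc2cc(OC)c(O)c(OC)c2)CO1 | intermediate
18 | para-quinone methide of 17 on the second arm (not isolated) | CC1(C)OC[C@H]([C@H](O)c2cc(OC)c(O)c(OC)c2)[C@@H](C=C2C=C(OC)C(=O)C(OC)=C2)CO1 | intermediate
19 | huazhongilexin 9,9'-O-isopropylidene acetal, all-trans (2S,3R,4R,5S)-2,5-bis(4-hydroxy-3,5-dimethoxyphenyl)oxolane with the 3- and 4-CH2O arms bridged by CMe2 (trans-fused 2,2-dimethyl-1,3-dioxepane) | COc1cc([C@H]2O[C@H](c3cc(OC)c(O)c(OC)c3)[C@H]3COC(C)(C)OC[C@H]23)cc(OC)c1O | intermediate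
20 | huazhongilexin, [(2S,3R,4R,5S)-2,5-bis(4-hydroxy-3,5-dimethoxyphenyl)oxolane-3,4-diyl]dimethanol | COc1cc([C@H]2O[C@H](c3cc(OC)c(O)c(OC)c3)[C@@H](CO)[C@@H]2CO)cc(OC)c1O | target

Total step count: 9. Longest linear sequence: 9 steps (sinapic acid to huazhongilexin; the dimerisation in step 4 joins two molecules of the same intermediate).

Steps most likely to fail

1. Step 8, the step that carries the new method. Five processes could defeat it: the substrate may be too large to bind productively; water may be delivered to the wrong methide face, giving the C2 epimer; a bound methide may lose the C3 or C4 proton and tautomerise to a styrene, erasing a stereocentre; the carbinol or the product ether may be oxidised further to a ketone; and the second methide may be hydrated instead of closing the ring. The fallback uses known quinone methide chemistry, sets out from 15 and returns at 19. Oxidation of both phenols with Ag2O in dry CH2Cl2 should give the bis(quinone methide) F1. After filtration, stirring in THF/water at neutral pH lets water add to one methide and the resulting benzylic hydroxyl close onto the other by oxa-Michael addition, giving 19. Both new centres would then be under substrate control only, so the all-trans isomer would have to be separated from its C2/C5 epimers by chromatography.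

2. Step 4. The coupling may show poor facial selectivity (meso or mixed dimers). The enolate may also be consumed by protonation or chlorination without C–C bond formation, and the Lewis acid may strip the benzyl ethers flanked by two methoxy groups. The fallback is a stepwise construction that sets out from 8 and returns at 12. Alkylation of the sodium enolate of 8 (NaN(SiMe3)2, THF, −78 °C) with tert-butyl bromoacetate should give the succinate imide F2, with the new centre R by the same facial bias. LiBH4 then removes the auxiliary to give the hydroxy ester F3, and TsOH (cat.) in warm toluene closes it to the (R)-β-benzyl-γ-butyrolactone F4. The lithium enolate of F4 (LiN(SiMe3)2, THF, −78 °C) is alkylated trans to the existing substituent with 4-benzyloxy-3,5-dimethoxybenzyl bromide F5 (from the corresponding benzyl alcohol and PBr3) to give the trans-(3R,4R)-lactone F6. LiAlH4 reduces this lactone to diol 12.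

3. Step 6. Closure of the seven-membered ring may lose out to open-chain mixed ketals or oligomers, and the strained acetal may be shed again on silica or in step 7. The fallback is a change of protecting group that sets out from 12 and returns at 20. Ac2O/pyridine should give the diacetate F7, and hydrogenolysis (H2, Pd/C, EtOAc) then gives the bisphenol diacetate F8. The oxidase step run on this bisphenol under the conditions of step 8 gives huazhongilexin 9,9'-di-O-acetate F9, and methanolysis with K2CO3 in degassed MeOH at rt gives 20.

Further compounds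
F1 | step 8 | (5R,6R)-5,6-bis[(3,5-dimethoxy-4-oxocyclohexa-2,5-dien-1-ylidene)methyl]-2,2-dimethyl-1,3-dioxepane, the bis(quinone methide) of 15 | CC1(C)OC[C@H](C=C2C=C(OC)C(=O)C(OC)=C2)[C@@H](C=C2C=C(OC)C(=O)C(OC)=C2)CO1
F2 | step 4 | (S)-4-benzyl-3-[(R)-2-(4-benzyloxy-3,5-dimethoxybenzyl)-4-tert-butoxy-4-oxobutanoyl]oxazolidin-2-one | CC(C)(C)OC(=O)C[C@@H](Cc1cc(OC)c(OCc2ccccc2)c(OC)c1)C(=O)N1[C@@H](Cc2ccccc2)COC1=O
F3 | step 4 | tert-butyl (R)-3-(4-benzyloxy-3,5-dimethoxybenzyl)-4-hydroxybutanoate | CC(C)(C)OC(=O)C[C@@H](Cc1cc(OC)c(OCc2ccccc2)c(OC)c1)CO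
F4 | step 4 | (R)-4-(4-benzyloxy-3,5-dimethoxybenzyl)dihydrofuran-2(3H)-one | O=C1C[C@@H](Cc2cc(OC)c(OCc3ccccc3)c(OC)c2)CO1
F5 | step 4 | 4-benzyloxy-3,5-dimethoxybenzyl bromide | COc1cc(CBr)cc(OC)c1OCc1ccccc1
F6 | step 4 | (3R,4R)-3,4-bis(4-benzyloxy-3,5-dimethoxybenzyl)dihydrofuran-2(3H)-one | O=C1[C@H](Cc2cc(OC)c(OCc3ccccc3)c(OC)c2)[C@@H](Cc2cc(OC)c(OCc3ccccc3)c(OC)c2)CO1
F7 | step 6 | (2R,3R)-2,3-bis(4-benzyloxy-3,5-dimethoxybenzyl)butane-1,4-diyl diacetate | CC(=O)OC[C@H](Cc1cc(OC)c(OCc2ccccc2)c(OC)c1)[C@@H](Cc1cc(OC)c(OCc2ccccc2)c(OC)c1)COC(C)=O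
F8 | step 6 | (2R,3R)-2,3-bis(4-hydroxy-3,5-dimethoxybenzyl)butane-1,4-diyl diacetate | CC(=O)OC[C@H](Cc1cc(OC)c(O)c(OC)c1)[C@@H](Cc1cc(OC)c(O)c(OC)c1)COC(C)=O
F9 | step 6 | huazhongilexin 9,9'-di-O-acetate | COc1cc([C@H]2O[C@H](c3cc(OC)c(O)c(OC)c3)[C@@H](COC(C)=O)[C@@H]2COC(C)=O)cc(OC)c1O
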